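Ring C is reached through a temporary C2–C4 bond, later traded for C2–C3. The feature exploited: the hydrogen on C2 is activated by O1 and ring B, and C2 lies 1,5 to C4 (path C4, C4a, C8a, O1, C2). A chiral dirhodium carbene at the future C4 inserts into one enantiotopic C2–H bond. This single operation closes a cis-2-aryl-2,3-dihydrobenzofuran and fixes C2. The precursor is a ring-A aryldiazoacetate whose O1 carries the ring-B benzyl group, prenyl groups and silyl ethers already in place. Hydroxylation, redox adjustment and a chelated alpha-ketol shift of C2 enlarge the ring and relay C2 to C3.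

Key step: step 11

Assumption: in this class of benzyl ether insertion the catalyst made from (S)-tert-leucine is taken to give the (2R,3S)-cis ester, so the mirror-image catalyst Rh2(R-PTTL)4 is specified for the (2S,3R) series needed here; the sense should be confirmed on the first batch by crystallography or circular dichroism, and the two antipodes can be exchanged with no other change.

Abbreviations: TBS = tert-butyldimethylsilyl; prenyl = 3-methylbut-2-enyl. C2, C3, C4 and O1 follow flavanone numbering unless a benzofuran name is given. The target is (2R,3R), trans.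

Step 1
Reactants: 1 2,4-dihydroxyphenylacetic acid
Product: 2 6-hydroxybenzofuran-2(3H)-one
Conditions: p-TsOH·H2O (5 mol %), toluene, reflux, Dean–Stark
Reagents that add atoms: none
Why: Acid-catalysed lactonisation can engage only the ortho hydroxyl (five-membered ring), so the future O1 is masked as an aryl ester while the future 7-OH stays free and the two phenols are told apart.

Step 2
Reactants: 2 6-hydroxybenzofuran-2(3H)-one
Product: 3 5-bromo-6-hydroxybenzofuran-2(3H)-one
Conditions: NBS (1.0 equiv), MeCN, −10 → 0 °C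
Reagents that add atoms: N-bromosuccinimide, O=C1CCC(=O)N1Br
Why: Electrophilic aromatic bromination is steered by the free phenol to C5, which is ortho to OH and para to the lactone oxygen, rather than to C7, which is wedged between two oxygens, and the acylated O1 tempers the ring enough to stop at one bromine.

Step 3
Reactants: 3 5-bromo-6-hydroxybenzofuran-2(3H)-one
Product: 4 5-bromo-6-(TBS-oxy)benzofuran-2(3H)-one
Conditions: TBSCl, imidazole, CH2Cl2, 0 °C → rt
Reagents that add atoms: tert-butyldimethylsilyl chloride, CC(C)(C)[Si](C)(C)Cl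
Why: Imidazole-promoted O-silylation of the only free phenol leaves the enolisable lactone closed, and a silyl ether is the mask that can be removed at the end without acid (prenyl cyclisation) or base (opening of ring C).

Step 4
Reactants: 4 5-bromo-6-(TBS-oxy)benzofuran-2(3H)-one; 5 tributyl(3-methylbut-2-enyl)stannane
Product: 6 6-(TBS-oxy)-5-prenylbenzofuran-2(3H)-one
Conditions: Pd(PPh3)4 (5 mol %), degassed toluene, 105 °C
Reagents that add atoms: none
Why: In this Migita–Kosugi–Stille coupling the aryl bromide adds oxidatively to zerovalent palladium, prenyl is transferred from tin, and reductive elimination at the unsubstituted allyl terminus should give the linear prenyl arene under neutral, fluoride-free conditions that spare lactone and silyl ether.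

Step 5
Reactants: 6 6-(TBS-oxy)-5-prenylbenzofuran-2(3H)-one
Product: 7 methyl 2-[4-(TBS-oxy)-2-hydroxy-5-prenylphenyl]acetate
Conditions: MeOH, camphorsulfonic acid (10 mol %), 23–40 °C; solid NaHCO3 before evaporation
Reagents that add atoms: methanol, CO
Why: Acid-catalysed transesterification of the reactive aryl lactone by solvent methanol frees the O1 phenol and forms the methyl ester at once, the aryl silyl ether and the trisubstituted alkene tolerate catalytic sulfonic acid at this temperature, and neutralising first prevents re-lactonisation.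

Step 6
Reactants: 8 3-bromo-4-hydroxybenzaldehyde
Product: 9 3-bromo-4-(TBS-oxy)benzaldehyde
Conditions: TBSCl, imidazole, CH2Cl2, 0 °C → rt
Reagents that add atoms: tert-butyldimethylsilyl chloride, CC(C)(C)[Si](C)(C)Cl
Why: This is a routine imidazole-promoted phenol silylation that gives ring B the same mask as ring A, so one final operation frees both phenols.

Step 7
Reactants: 9 3-bromo-4-(TBS-oxy)benzaldehyde; 5 tributyl(3-methylbut-2-enyl)stannane
Product: 10 4-(TBS-oxy)-3-prenylbenzaldehyde
Conditions: Pd(PPh3)4 (5 mol %), degassed toluene, 105 °C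
Reagents that add atoms: none
Why: This Migita–Kosugi–Stille prenylation runs as in step 4, the aldehyde being inert to the neutral tin reagent and zerovalent palladium.

Step 8
Reactants: 10 4-(TBS-oxy)-3-prenylbenzaldehyde
Product: 11 [4-(TBS-oxy)-3-prenylphenyl]methanol
Conditions: NaBH4, THF–EtOH, 0 °C, short reaction time; H2O
Reagents that add atoms: none
Why: Borohydride reduction of the aldehyde is fast at 0 °C, so the para silyl ether is exposed only briefly to alkoxide, and the alkene is untouched.

Step 9
Reactants: 7 methyl 2-[4-(TBS-oxy)-2-hydroxy-5-prenylphenyl]acetate; 11 [4-(TBS-oxy)-3-prenylphenyl]methanol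
Product: 12 methyl 2-[4-(TBS-oxy)-2-{[4-(TBS-oxy)-3-prenylphenyl]methoxy}-5-prenylphenyl]acetate
Conditions: PPh3, DIAD, THF, 0 °C → rt
Reagents that add atoms: none
Why: Mitsunobu etherification joins the only free phenol to the only free primary alcohol under neutral conditions, which avoids both a labile para-silyloxybenzyl halide and a carbonate base that could shuffle aryl silyl groups.

Step 10
Reactants: 12 the benzyl ether ester of step 9
Product: 13 methyl 2-diazo-2-[4-(TBS-oxy)-2-{[4-(TBS-oxy)-3-prenylphenyl]methoxy}-5-prenylphenyl]acetate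
Conditions: 4-acetamidobenzenesulfonyl azide, DBU, dry MeCN, 0 °C → rt
Reagents that add atoms: 4-acetamidobenzenesulfonyl azide, CC(=O)Nc1ccc(cc1)S(=O)(=O)N=[N+]=[N-]
Why: In this Regitz diazo transfer the arylacetate enolate formed by DBU attacks the terminal azide nitrogen and the adduct collapses to diazo ester and sulfonamide, while strictly dry solvent keeps the amidine from cleaving the aryl silyl ethers.

Step 11
Reactants: 13 the aryldiazoacetate of step 10
Product: 14 methyl (2S,3R)-6-(TBS-oxy)-2-[4-(TBS-oxy)-3-prenylphenyl]-5-prenyl-2,3-dihydrobenzofuran-3-carboxylate (cis; the benzofuran C2 is the target C2 with its final geometry)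
Conditions: Rh2(R-PTTL)4 = dirhodium tetrakis[N-phthaloyl-(R)-tert-leucinate] (1.5 mol %), 4 Å molecular sieves, toluene, −60 °C, slow addition of 13 at high dilution
Reagents that add atoms: none
Why: The diazo carbon binds an axial site of the divalent rhodium dimer, N2 departs, and the donor–acceptor carbene takes up the benzylic ether C–H bond in one asynchronous event in which hydrogen runs ahead of carbon and the transient positive charge on C2 is shared by O1 and the para-silyloxy ring B. The closest known reaction type is the enantioselective intramolecular C–H insertion of methyl 2-(2-benzyloxyaryl)-2-diazoacetates with phthalimido amino acid derived dirhodium tetracarboxylates, which gives cis-2-aryl-2,3-dihydrobenzofuran-3-carboxylates. The single new ring, the five-membered oxygen heterocycle, closes by 1,5-insertion (C2–C4 bond in flavanone numbering), and the ortho-phenylene tether puts no other C–H bond within reach. C2 is set by the catalyst, whose phthalimido-walled pocket picks one of the two enantiotopic benzylic hydrogens; the ester-bearing carbon is set in the same event as the kinetic cis partner because ring B turns away from the ligand wall, and this second centre is erased again in step 12. The selectivity needed is insertion over attack on the prenyl groups, carbene dimerisation and capture of water. The ring-A prenyl is meta to the carbene carbon and out of reach, the ring-B prenyl could react only through a macrocycle, a bulky donor–acceptor carbene cyclopropanates trisubstituted alkenes only sluggishly, and slow addition at high dilution over sieves suppresses every bimolecular path.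

Step 12
Reactants: 14 the cis ester of step 11
Product: 16 methyl (2R,3S)-6-(TBS-oxy)-2-[4-(TBS-oxy)-3-prenylphenyl]-3-hydroxy-5-prenyl-2,3-dihydrobenzofuran-3-carboxylate (OH trans and ester cis to the 2-aryl group; C2 geometry unchanged, descriptor changed by priority only), via potassium enolate 15 (not isolated)
Conditions: KN(SiMe3)2 (1.1 equiv), THF, −78 °C; 2-(phenylsulfonyl)-3-phenyloxaziridine (1.3 equiv), −78 °C; AcOH quench at −78 °C
Reagents that add atoms: 2-(phenylsulfonyl)-3-phenyloxaziridine, O=S(=O)(c1ccccc1)N1OC1c1ccccc1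
Why: In this Davis oxidation the benzylic ester enolate forms at −78 °C, where expulsion of the O1 phenoxide (the reverse of a 5-endo-trig addition, with the C2–O1 bond near the nodal plane of the enolate) should remain slow, and the bulky oxaziridine delivers oxygen to the face opposite the C2 aryl group, which sets the carbinol as 3S.

Step 13
Reactants: 16 the hydroxy ester of step 12
Product: 17 (2R,3R)-6-(TBS-oxy)-2-[4-(TBS-oxy)-3-prenylphenyl]-3-(hydroxymethyl)-5-prenyl-2,3-dihydrobenzofuran-3-ol
Conditions: iBu2AlH (DIBAL-H, 4 equiv), CH2Cl2, −78 → 0 °C; aq. potassium sodium tartrate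
Reagents that add atoms: none
Why: Exhaustive aluminium hydride reduction of the ester needs no control at the aldehyde stage, and aryl silyl ethers, the benzylic ether and trisubstituted alkenes are inert to this hydride below 0 °C, so both stereocentres are carried through unchanged.

Step 14
Reactants: 17 the diol of step 13
Product: 18 (2R,3S)-6-(TBS-oxy)-2-[4-(TBS-oxy)-3-prenylphenyl]-3-hydroxy-5-prenyl-2,3-dihydrobenzofuran-3-carbaldehyde
Conditions: SO3·pyridine, DMSO, Et3N, CH2Cl2, 0 °C; used without chromatography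
Reagents that add atoms: none
Why: Parikh–Doering oxidation converts only the primary alcohol, because the tertiary carbinol cannot be oxidised and activated DMSO neither cleaves 1,2-diols nor touches prenyl alkenes, and the aldehyde has no alpha hydrogen to lose.

Step 15
Reactants: 18 the hydroxy aldehyde of step 14
Product: 20 (2R,3R)-7-(TBS-oxy)-2-[4-(TBS-oxy)-3-prenylphenyl]-3-hydroxy-6-prenylchroman-4-one (2,3-trans), via aluminium alkoxide 19 (not isolated)
Conditions: Al(OtBu)3 (1.1 equiv), toluene, 23 → 60 °C; aq. potassium sodium tartrate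
Reagents that add atoms: none
Why: In this alpha-ketol (acyloin) rearrangement aluminium holds the carbinol oxygen as alkoxide and the formyl oxygen in a five-membered chelate, the O1-bearing benzylic C2 moves with retention from the carbinol carbon to the formyl carbon while the carbinol carbon becomes the C4 ketone conjugated with the oxygenated ring A (the driving force, and the reason C2 rather than the ring-A carbon should leave), and in the syn-chelated geometry of the 3S epimer C2 meets the formyl face that gives the 3R, 2,3-trans carbinol, which is also the more stable epimer.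

Step 16
Reactants: 20 the bis-silyl dihydroflavonol of step 15
Product: 21 lespeflorin B1, (2R,3R)-3,7-dihydroxy-2-(4-hydroxy-3-prenylphenyl)-6-prenylchroman-4-one
Conditions: Bu4NF/AcOH (1:1, 2.5 equiv), THF, 0 °C
Reagents that add atoms: none
Why: Fluoride cleaves both aryl silyl ethers while acetic acid protonates each phenoxide as it forms, which should suppress quinone-methide opening of ring C at C2 and enolisation at C3, and no acid strong enough to cyclise the ortho-prenylphenols to chromans is present.

Compound list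
1 | 2,4-dihydroxyphenylacetic acid | OC(=O)Cc1ccc(O)cc1O | starting material
2 | 6-hydroxybenzofuran-2(3H)-one | O=C1Cc2ccc(O)cc2O1 | intermediate
3 | 5-bromo-6-hydroxybenzofuran-2(3H)-one | O=C1Cc2cc(Br)c(O)cc2O1 | intermediate
4 | 5-bromo-6-(TBS-oxy)benzofuran-2(3H)-one | O=C1Cc2cc(Br)c(O[Si](C)(C)C(C)(C)C)cc2O1 | intermediate
5 | tributyl(3-methylbut-2-enyl)stannane | CCCC[Sn](CCCC)(CCCC)CC=C(C)C | starting material
6 | 6-(TBS-oxy)-5-prenylbenzofuran-2(3H)-one | O=C1Cc2cc(CC=C(C)C)c(O[Si](C)(C)C(C)(C)C)cc2O1 | intermediate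
7 | methyl 2-[4-(TBS-oxy)-2-hydroxy-5-prenylphenyl]acetate | COC(=O)Cc1cc(CC=C(C)C)c(O[Si](C)(C)C(C)(C)C)cc1O | intermediate
8 | 3-bromo-4-hydroxybenzaldehyde | O=Cc1ccc(O)c(Br)c1 | starting material
9 | 3-bromo-4-(TBS-oxy)benzaldehyde | O=Cc1ccc(O[Si](C)(C)C(C)(C)C)c(Br)c1 | intermediate
10 | 4-(TBS-oxy)-3-prenylbenzaldehyde | O=Cc1ccc(O[Si](C)(C)C(C)(C)C)c(CC=C(C)C)c1 | intermediate
11 | [4-(TBS-oxy)-3-prenylphenyl]methanol | OCc1ccc(O[Si](C)(C)C(C)(C)C)c(CC=C(C)C)c1 | intermediate
12 | methyl 2-[4-(TBS-oxy)-2-{[4-(TBS-oxy)-3-prenylphenyl]methoxy}-5-prenylphenyl]acetate | COC(=O)Cc1cc(CC=C(C)C)c(O[Si](C)(C)C(C)(C)C)cc1OCc1ccc(O[Si](C)(C)C(C)(C)C)c(CC=C(C)C)c1 | intermediate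
13 | methyl 2-diazo-2-[4-(TBS-oxy)-2-{[4-(TBS-oxy)-3-prenylphenyl]methoxy}-5-prenylphenyl]acetate | COC(=O)C(=[N+]=[N-])c1cc(CC=C(C)C)c(O[Si](C)(C)C(C)(C)C)cc1OCc1ccc(O[Si](C)(C)C(C)(C)C)c(CC=C(C)C)c1 | intermediate
14 | methyl (2S,3R)-cis-6-(TBS-oxy)-2-[4-(TBS-oxy)-3-prenylphenyl]-5-prenyl-2,3-dihydrobenzofuran-3-carboxylate | CC(C)=CCc1cc([C@H]2Oc3cc(O[Si](C)(C)C(C)(C)C)c(CC=C(C)C)cc3[C@H]2C(=O)OC)ccc1O[Si](C)(C)C(C)(C)C | intermediate
15 | potassium enolate of 14 (C2 geometry retained) | CC(C)=CCc1cc([C@H]2Oc3cc(O[Si](C)(C)C(C)(C)C)c(CC=C(C)C)cc3C2=C([O-])OC)ccc1O[Si](C)(C)C(C)(C)C.[K+] | intermediate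
16 | methyl (2R,3S)-6-(TBS-oxy)-2-[4-(TBS-oxy)-3-prenylphenyl]-3-hydroxy-5-prenyl-2,3-dihydrobenzofuran-3-carboxylate | CC(C)=CCc1cc([C@H]2Oc3cc(O[Si](C)(C)C(C)(C)C)c(CC=C(C)C)cc3[C@@]2(O)C(=O)OC)ccc1O[Si](C)(C)C(C)(C)C | intermediate
17 | (2R,3R)-6-(TBS-oxy)-2-[4-(TBS-oxy)-3-prenylphenyl]-3-(hydroxymethyl)-5-prenyl-2,3-dihydrobenzofuran-3-ol | CC(C)=CCc1cc([C@H]2Oc3cc(O[Si](C)(C)C(C)(C)C)c(CC=C(C)C)cc3[C@@]2(O)CO)ccc1O[Si](C)(C)C(C)(C)C | intermediate
18 | (2R,3S)-6-(TBS-oxy)-2-[4-(TBS-oxy)-3-prenylphenyl]-3-hydroxy-5-prenyl-2,3-dihydrobenzofuran-3-carbaldehyde | CC(C)=CCc1cc([C@H]2Oc3cc(O[Si](C)(C)C(C)(C)C)c(CC=C(C)C)cc3[C@@]2(O)C=O)ccc1O[Si](C)(C)C(C)(C)C | intermediate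
19 | di-tert-butoxyaluminium alkoxide of 18 | CC(C)=CCc1cc([C@H]2Oc3cc(O[Si](C)(C)C(C)(C)C)c(CC=C(C)C)cc3[C@@]2(O[Al](OC(C)(C)C)OC(C)(C)C)C=O)ccc1O[Si](C)(C)C(C)(C)C | intermediate
20 | (2R,3R)-7-(TBS-oxy)-2-[4-(TBS-oxy)-3-prenylphenyl]-3-hydroxy-6-prenylchroman-4-one | CC(C)=CCc1cc([C@H]2Oc3cc(O[Si](C)(C)C(C)(C)C)c(CC=C(C)C)cc3C(=O)[C@@H]2O)ccc1O[Si](C)(C)C(C)(C)C | intermediate
21 | lespeflorin B1, (2R,3R) | CC(C)=CCc1cc([C@H]2Oc3cc(O)c(CC=C(C)C)cc3C(=O)[C@@H]2O)ccc1O | target

Total step count: 16. Longest linear sequence: 13 (steps 1–5 and 9–16).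

Steps most likely to fail

1. Step 15. Four things may go wrong:
- The ring-A carbon may migrate in place of C2.
- The tertiary benzylic hydroxyl may be lost, with aromatisation of the five-membered ring.
- The bond from C2 to the carbinol carbon may ionise stepwise and erode C2.
- Ring C may open by beta-elimination after the shift.

The fallback sets out from 16 and returns at 21. It replaces the free ketol shift by the organoaluminium-promoted rearrangement of an alpha-silyloxy aldehyde, a semipinacol-type variant in which neither a free tertiary benzylic alcohol nor a basic alkoxide is present. Silylation of 16 (Et3SiOTf, 2,6-lutidine, CH2Cl2, 0 °C) should give methyl (2R,3S)-6-(TBS-oxy)-2-[4-(TBS-oxy)-3-prenylphenyl]-5-prenyl-3-(triethylsilyloxy)-2,3-dihydrobenzofuran-3-carboxylate F1. One equivalent of iBu2AlH at −78 °C should stop at (2R,3S)-6-(TBS-oxy)-2-[4-(TBS-oxy)-3-prenylphenyl]-5-prenyl-3-(triethylsilyloxy)-2,3-dihydrobenzofuran-3-carbaldehyde F2, which also removes the separate oxidation. Me2AlCl (2.5 equiv, CH2Cl2, −78 → −20 °C) scavenges protons and can bridge a silyloxy and a carbonyl oxygen. It should drive C2 to the formyl carbon with transfer of silicon to the new oxygen, giving (2R,3R)-7-(TBS-oxy)-2-[4-(TBS-oxy)-3-prenylphenyl]-6-prenyl-3-(triethylsilyloxy)chroman-4-one F3. The conditions of step 16 with one more equivalent of fluoride then remove all three silyl groups.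

2. Step 11. The catalyst may discriminate poorly between the two benzylic hydrogens of this heavily substituted substrate. The carbene may also be diverted by bimolecular attack on prenyl alkenes or their allylic C–H bonds, or by dimerisation.

The fallback sets out from 4 and 9 and returns at 14. It runs the insertion before any alkene is present and installs both prenyl groups afterwards. Methanolysis of 4 as in step 5 gives methyl 2-[5-bromo-4-(TBS-oxy)-2-hydroxyphenyl]acetate F4. Borohydride reduction of 9 gives [3-bromo-4-(TBS-oxy)phenyl]methanol F5. Mitsunobu coupling gives methyl 2-[5-bromo-2-{[3-bromo-4-(TBS-oxy)phenyl]methoxy}-4-(TBS-oxy)phenyl]acetate F6, and Regitz transfer gives its 2-diazo derivative F7. The same rhodium catalyst should close methyl (2S,3R)-cis-5-bromo-2-[3-bromo-4-(TBS-oxy)phenyl]-6-(TBS-oxy)-2,3-dihydrobenzofuran-3-carboxylate F8. Its bromine atoms allow recrystallisation to raise the optical purity and a crystallographic check of the absolute sense. A twofold Migita–Kosugi–Stille coupling with 5 (Pd(PPh3)4, toluene, 105 °C) then gives 14. Any epimerisation at the ester carbon during heating is harmless, because step 12 planarises that centre.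

3. Step 12. The enolate may expel the O1 phenoxide and open the ring. Oxygen transfer may leak to the face syn to ring B, which would feed the cis ketol in step 15. The product alkoxide may add to the sulfonimine.

The fallback sets out from 14 and returns at 16. It avoids a metal enolate by a Rubottom-type oxidation of a neutral ketene acetal. Soft enolisation (Me3SiOTf, Et3N, CH2Cl2, 0 °C) should give the methyl trimethylsilyl ketene acetal of 14 F9. The same N-sulfonyloxaziridine in CH2Cl2 at 0 °C → rt oxidises this very electron-rich alkene far faster than the prenyl groups and again from the face opposite ring B. After silyl migration this gives methyl (2R,3S)-6-(TBS-oxy)-2-[4-(TBS-oxy)-3-prenylphenyl]-5-prenyl-3-(trimethylsilyloxy)-2,3-dihydrobenzofuran-3-carboxylate F10. Citric acid in MeOH removes the trimethylsilyl group selectively and gives 16.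

Further compounds
F1 | step 15 | methyl (2R,3S)-6-(TBS-oxy)-2-[4-(TBS-oxy)-3-prenylphenyl]-5-prenyl-3-(triethylsilyloxy)-2,3-dihydrobenzofuran-3-carboxylate | CC(C)=CCc1cc([C@H]2Oc3cc(O[Si](C)(C)C(C)(C)C)c(CC=C(C)C)cc3[C@@]2(O[Si](CC)(CC)CC)C(=O)OC)ccc1O[Si](C)(C)C(C)(C)C
F2 | step 15 | (2R,3S)-6-(TBS-oxy)-2-[4-(TBS-oxy)-3-prenylphenyl]-5-prenyl-3-(triethylsilyloxy)-2,3-dihydrobenzofuran-3-carbaldehyde | CC(C)=CCc1cc([C@H]2Oc3cc(O[Si](C)(C)C(C)(C)C)c(CC=C(C)C)cc3[C@@]2(O[Si](CC)(CC)CC)C=O)ccc1O[Si](C)(C)C(C)(C)C
F3 | step 15 | (2R,3R)-7-(TBS-oxy)-2-[4-(TBS-oxy)-3-prenylphenyl]-6-prenyl-3-(triethylsilyloxy)chroman-4-one | CC(C)=CCc1cc([C@H]2Oc3cc(O[Si](C)(C)C(C)(C)C)c(CC=C(C)C)cc3C(=O)[C@@H]2O[Si](CC)(CC)CC)ccc1O[Si](C)(C)C(C)(C)C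
F4 | step 11 | methyl 2-[5-bromo-4-(TBS-oxy)-2-hydroxyphenyl]acetate | COC(=O)Cc1cc(Br)c(O[Si](C)(C)C(C)(C)C)cc1O
F5 | step 11 | [3-bromo-4-(TBS-oxy)phenyl]methanol | OCc1ccc(O[Si](C)(C)C(C)(C)C)c(Br)c1
F6 | step 11 | methyl 2-[5-bromo-2-{[3-bromo-4-(TBS-oxy)phenyl]methoxy}-4-(TBS-oxy)phenyl]acetate | COC(=O)Cc1cc(Br)c(O[Si](C)(C)C(C)(C)C)cc1OCc1ccc(O[Si](C)(C)C(C)(C)C)c(Br)c1
F7 | step 11 | methyl 2-[5-bromo-2-{[3-bromo-4-(TBS-oxy)phenyl]methoxy}-4-(TBS-oxy)phenyl]-2-diazoacetate | COC(=O)C(=[N+]=[N-])c1cc(Br)c(O[Si](C)(C)C(C)(C)C)cc1OCc1ccc(O[Si](C)(C)C(C)(C)C)c(Br)c1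
F8 | step 11 | methyl (2S,3R)-cis-5-bromo-2-[3-bromo-4-(TBS-oxy)phenyl]-6-(TBS-oxy)-2,3-dihydrobenzofuran-3-carboxylate | Brc1cc([C@H]2Oc3cc(O[Si](C)(C)C(C)(C)C)c(Br)cc3[C@H]2C(=O)OC)ccc1O[Si](C)(C)C(C)(C)C
F9 | step 12 | methyl trimethylsilyl ketene acetal of 14 | CC(C)=CCc1cc([C@H]2Oc3cc(O[Si](C)(C)C(C)(C)C)c(CC=C(C)C)cc3C2=C(OC)O[Si](C)(C)C)ccc1O[Si](C)(C)C(C)(C)C
F10 | step 12 | methyl (2R,3S)-6-(TBS-oxy)-2-[4-(TBS-oxy)-3-prenylphenyl]-5-prenyl-3-(trimethylsilyloxy)-2,3-dihydrobenzofuran-3-carboxylate | CC(C)=CCc1cc([C@H]2Oc3cc(O[Si](C)(C)C(C)(C)C)c(CC=C(C)C)cc3[C@@]2(O[Si](C)(C)C)C(=O)OC)ccc1O[Si](C)(C)C(C)(C)C
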